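Count 7.08 initiator lost to spent initiator for every chain begun: the spending step and the chain-starting step both take free monomer plus initiator, so free monomer cancels from the ratio of their rates, and the spending constant is the larger.

| flask | free monomer | pre-initiator | time |
|---|---|---|---|
| Friday's | 0.020 M | 0.40 mM | 10 d |
| Saturday's | 0.012 M | 0.40 mM | 10 d |
    free monomer + living end → monomer in chains + living end, rate k1*[living end]*[free monomer] (k1 = 107 M⁻¹ h⁻¹)
    free monomer + initiator → living end + monomer in chains (k2 = 1.07 M⁻¹ h⁻¹)
    pre-initiator → initiator (k3 = 0.487 h⁻¹)
    free monomer + initiator → spent initiator (k4 = 7.58 M⁻¹ h⁻¹)
- the average divides the monomer in chains by the number of chains begun, living and dead together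
- run time (Friday's): 10 d
* which of the two ends with the longer chains by the average number of monomer units in a chain (chains begun, living or dead) ("neither" if they lie within 10%) (Friday's / Saturday's / neither)
* average number of monomer units in a chain (chains begun, living or dead) at the end, Friday's
* average number of monomer units in a chain (chains begun, living or dead) at the end, Saturday's

Pre-initiator has a half-life of 0.059 d, and in Friday's the initiator has one of 0.19 d by the spending step alone at free monomer as charged, far shorter than the run; in Saturday's the same reckoning gives 0.318 d, far shorter too, so take the chains as begun at the start in both flasks.

Take an even split of the initiator, 0.5 to each step, as the zero of the scale. Against it stands the chain-starting share, the selectivity of initiation, the chain-starting constant over the sum of both: 12.4%.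

Both recipes charge 0.40 mM, so I reckon 0.0495 mM of living end in each. Propagation returns its living end, so free monomer decays pseudo-first-order and 28.1% of it remains after 10 d. Each initiator takes one free monomer by either step, so subtract the pre-initiator charge from the monomer charge. This puts Friday's at 285 and Saturday's at 169, and the longer chains in Friday's.

The forecast says Friday's, with 281 and 165: “the richer Friday feed gives the longer chains”. My figure stands slightly higher for Friday's and for Saturday's.

The flask gives Friday's, with 281 for Friday's and 165 for Saturday's, so the forecast held. Friday's holds 4.95 × 10⁻⁵ M of living end at 10.0 d, and the chain-starting share of the pre-initiator charge is 4.95 × 10⁻⁵ M.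

Apply the share to the neighbour of Saturday's charged with 1.6 × 10⁻⁴ M of pre-initiator: it gives 1.98 × 10⁻⁵ M of living end, 60.2% of the free monomer remaining, and a length of 238. That flask gives 230, with 1.98 × 10⁻⁵ M of living end.

The numbers of this flask are assumed.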